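**Retrosynthetic overview**

1. The target is an oxane ring (O1, C2–C6; Br on C5, CH3 on C2, two CH3 on C6) bonded through C2 to C1' of a cyclohexane ring (C1'–C6'; Cl on C3', Br and CH3 on C4'). These target locants are used for the corresponding atoms of every intermediate.
2. Late disconnections on the cyclohexane: C4'–Br and the C4' methyl come from HBr addition to a 4'-methylidene group next to C3'–Cl; C3'–Cl comes from reductive α-chlorination of a cyclohex-2'-en-4'-one; the 4'-oxygen comes from allylic oxidation of a cyclohex-2'-ene.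
3. Oxane ring: O1–C6 and C5–Br come from bromoetherification of the C2 tertiary alcohol onto the trisubstituted alkene of the side chain.
4. Cyclohexene ring: Diels–Alder disconnection of C1'–C6' and C4'–C5' into the diene C1'=C2'–C3'=C4' carried by C2 (from (R)-linalool by Heck vinylation) and acrolein as an ethylene equivalent (C5', C6'; formyl carbon later lost as CO). Enabling feature: C5' and C6' form an unsubstituted CH2–CH2 edge of the cyclohexane ring, C1' is its only carbon-substituted atom and both halogens sit on C3'/C4', so ring C1'–C6' is the adduct of a 1-substituted buta-1,3-diene and ethylene, and the C2'=C3' double bond of that adduct steers oxygen to C4' and chlorine to C3'.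
5. Ring order: cyclohexene ring first (step 3), oxane ring second (step 6). C2 is bought with (R)-linalool, C1' is set by the catalyst of the key step, and C5, C3' and C4' are relayed from these by substrate control.

Key step: step 3

Remark: (R)-(−)-linalool of high enantiomeric purity, vinyl bromide and acrolein are taken as commercial starting materials.

**Route**

Step 1
Reactants: 1 (R)-(−)-linalool [(3R)-3,7-dimethylocta-1,6-dien-3-ol]; 2 vinyl bromide (bromoethene)
Product: 3 (3E,5R)-5,9-dimethyldeca-1,3,8-trien-5-ol
Conditions: Pd(OAc)2 (5 mol%), Bu4NCl, NaHCO3, DMF, 60 °C, sealed vessel; 1 in threefold excess over 2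
Reagents that add atoms: none
Why: Heck reaction (vinylation of the monosubstituted alkene): the vinylpalladium bromide should add with the vinyl group at the terminal CH2, and β-hydride elimination is only possible away from the quaternary carbinol carbon, which should give the (E)-diene, leave the trisubstituted alkene and the stereocentre untouched and, with 1 in excess, limit a second vinylation.

Step 2
Reactants: 3 (3E,5R)-5,9-dimethyldeca-1,3,8-trien-5-ol
Product: 4 tert-butyl{[(3E,5R)-5,9-dimethyldeca-1,3,8-trien-5-yl]oxy}dimethylsilane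
Conditions: t-BuMe2SiOSO2CF3, 2,6-lutidine, CH2Cl2, −78 °C to 0 °C
Reagents that add atoms: tert-butyldimethylsilyl trifluoromethanesulfonate, CC(C)(C)[Si](C)(C)OS(=O)(=O)C(F)(F)F
Why: Silyl ether formation: the silyl triflate with 2,6-lutidine should silylate the hindered tertiary alcohol without ionising it, which masks the hydroxyl against lactol formation and acid in steps 3 and 4; no stereocentre is formed.

Step 3
Reactants: 4 tert-butyl{[(3E,5R)-5,9-dimethyldeca-1,3,8-trien-5-yl]oxy}dimethylsilane; 5 acrolein (prop-2-enal)
Product: 6 (1R,2S)-2-[(2R)-2-{[tert-butyl(dimethyl)silyl]oxy}-6-methylhept-5-en-2-yl]cyclohex-3-ene-1-carbaldehyde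
Conditions: (5S)-5-benzyl-2,2,3-trimethylimidazolidin-4-one hydrochloride (20 mol%), CH3CN/H2O 95:5, 0 °C to 23 °C; 5 in threefold excess
Reagents that add atoms: none
Why: Iminium-catalysed Diels–Alder reaction: the secondary amine condenses reversibly with 5 to a catalyst-bound (E)-iminium ion of lowered LUMO, which undergoes a concerted but asynchronous [4+2] cycloaddition with diene 4 and is hydrolysed to 6 with release of the amine. The closest known reaction type is the imidazolidinone-catalysed enantioselective cycloaddition of acrolein with 1-substituted acyclic dienes. The cyclohexene ring is closed by one suprafacial [π4s+π2s] event that forms C4'–C5' (unsubstituted diene terminus to the iminium β-carbon, leading bond) and C1'–C6' (hindered terminus to the α-carbon). The formyl-bearing carbon C6' should be set as (R) by the catalyst, whose benzyl group shields one face of the iminium ion, and C1' is tied to it by the endo transition state, which places the formyl group cis to the C1' side chain. The step needs ortho regiochemistry, endo selectivity and control of the diene face: the single donor substituent at C1' of the (E)-diene secures the first two, and because the existing stereocentre carries two sterically similar alkyl groups (methyl and 4-methylpent-3-enyl) beside the silyloxy group it cannot bias the diene faces, so the catalyst should decide the configuration at C1'. Acrolein acts as an ethylene equivalent, since its formyl carbon is extruded in step 4.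

Step 4
Reactants: 6 (1R,2S)-2-[(2R)-2-{[tert-butyl(dimethyl)silyl]oxy}-6-methylhept-5-en-2-yl]cyclohex-3-ene-1-carbaldehyde
Product: 7 tert-butyl{[(2R)-2-[(1R)-cyclohex-2-en-1-yl]-6-methylhept-5-en-2-yl]oxy}dimethylsilane
Conditions: RhCl3·3H2O (5 mol%), 1,3-bis(diphenylphosphino)propane (10 mol%), diglyme, 160 °C
Reagents that add atoms: none
Why: Tsuji–Wilkinson decarbonylation in its catalytic form: oxidative addition of the formyl C–H bond to rhodium, CO extrusion and C–H reductive elimination should excise the formyl carbon, so that C6' becomes CH2 and C1', which is not α to the carbonyl group, keeps its configuration as the only ring stereocentre.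

Step 5
Reactants: 7 tert-butyl{[(2R)-2-[(1R)-cyclohex-2-en-1-yl]-6-methylhept-5-en-2-yl]oxy}dimethylsilane
Product: 8 (2R)-2-[(1R)-cyclohex-2-en-1-yl]-6-methylhept-5-en-2-ol
Conditions: HF·pyridine, pyridine, THF, 0 °C to 23 °C
Reagents that add atoms: none
Why: Fluoride-induced desilylation of the tertiary silyl ether under pyridine-buffered conditions should free the C2 hydroxyl without touching the two alkenes or any stereocentre.

Step 6
Reactants: 8 (2R)-2-[(1R)-cyclohex-2-en-1-yl]-6-methylhept-5-en-2-ol
Product: 9 (2R,5S)-5-bromo-2-[(1R)-cyclohex-2-en-1-yl]-2,6,6-trimethyloxane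
Conditions: 2,4,4,6-tetrabromocyclohexa-2,5-dien-1-one (1.1 equiv), CH3NO2, 0 °C
Reagents that add atoms: 2,4,4,6-tetrabromocyclohexa-2,5-dien-1-one, O=C1C(Br)=CC(Br)(Br)C=C1Br
Why: Bromoetherification (bromonium-induced 6-endo cyclisation): the electrophile should be taken up by the electron-richer trisubstituted alkene and not by the ring alkene, and the tertiary hydroxyl opens the bromonium ion at its tertiary carbon anti to bromine through a chair transition state with bromine and the cyclohexenyl group equatorial and the C2 methyl axial, which should set C5 as (S) by substrate control from C2.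

Step 7
Reactants: 9 (2R,5S)-5-bromo-2-[(1R)-cyclohex-2-en-1-yl]-2,6,6-trimethyloxane
Product: 10 (4R)-4-[(2R,5S)-5-bromo-2,6,6-trimethyloxan-2-yl]cyclohex-2-en-1-one
Conditions: Rh2(C6H10NO)4 (dirhodium tetracaprolactamate, 1 mol%), t-BuOOH (70% in water, 5 equiv), K2CO3, CH2Cl2, 23 °C
Reagents that add atoms: tert-butyl hydroperoxide, CC(C)(C)OO
Why: Allylic C–H oxidation to the enone by a rhodium-catalysed tert-butylperoxyl radical chain: hydrogen abstraction and oxygenation should occur at the allylic methylene C4' and not at the allylic methine C1', which is shielded by the quaternary C2 of the oxane, and the oxane has no C–H next to oxygen; no stereocentre is formed.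

Step 8
Reactants: 10 (4R)-4-[(2R,5S)-5-bromo-2,6,6-trimethyloxan-2-yl]cyclohex-2-en-1-one
Product: 12 (2S,4R)-4-[(2R,5S)-5-bromo-2,6,6-trimethyloxan-2-yl]-2-chlorocyclohexan-1-one, via silyl enol ether 11 (not isolated)
Conditions: Et3SiH, RhCl(PPh3)3 (1 mol%), benzene, 50 °C; solvent exchange; then N-chlorosuccinimide, THF, 0 °C; aqueous work-up
Reagents that add atoms: N-chlorosuccinimide, O=C1CCC(=O)N1Cl
Why: Rhodium-catalysed 1,4-hydrosilylation of the enone gives the regiodefined silyl enol ether 11 (C4'=C3'), and electrophilic α-chlorination with N-chlorosuccinimide then occurs at C3' by axial attack on the half-chair in which the C1' substituent is equatorial, which should place chlorine trans to that substituent [(S) at C3'] by substrate control.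

Step 9
Reactants: 12 (2S,4R)-4-[(2R,5S)-5-bromo-2,6,6-trimethyloxan-2-yl]-2-chlorocyclohexan-1-one
Product: 13 (2R,5S)-5-bromo-2-[(1R,3S)-3-chloro-4-methylidenecyclohexyl]-2,6,6-trimethyloxane
Conditions: Cp2Ti(μ-Cl)(μ-CH2)AlMe2, pyridine (cat.), THF/toluene, −40 °C to 0 °C
Reagents that add atoms: μ-chloro-μ-methylene-bis(cyclopentadienyl)titanium dimethylaluminium, Cp2Ti(μ-Cl)(μ-CH2)AlMe2, C[Al-]1(C)C[Ti](C2C=CC=C2)(C2C=CC=C2)[Cl+]1
Why: Titanium methylidene (Wittig-type) carbonyl olefination: the non-basic CH2 transfer through an oxatitanacyclobutane should convert the ketone into the exocyclic alkene without enolising the α-chloro ketone, so that C3' keeps its configuration.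

Step 10
Reactants: 13 (2R,5S)-5-bromo-2-[(1R,3S)-3-chloro-4-methylidenecyclohexyl]-2,6,6-trimethyloxane
Product: 14 deoxy isocaespitol, (2R,5S)-5-bromo-2-[(1R,3S,4S)-4-bromo-3-chloro-4-methylcyclohexyl]-2,6,6-trimethyloxane
Conditions: HBr (anhydrous, 1.1 equiv), CH2Cl2, −78 °C
Reagents that add atoms: hydrogen bromide, Br
Why: Ionic Markovnikov hydrobromination: protonation of the exocyclic methylene gives the tertiary C4' cation, which is bridged by the neighbouring axial chlorine, so bromide should add to C4' anti to chlorine and give the trans-diaxial bromo chloride with bromine cis to the C1' substituent [(S) at C4'], which is also the thermodynamically preferred isomer.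

**Compound list**

1 | (R)-(−)-linalool, (3R)-3,7-dimethylocta-1,6-dien-3-ol | CC(C)=CCC[C@@](C)(O)C=C | starting material
2 | vinyl bromide (bromoethene) | C=CBr | starting material
3 | (3E,5R)-5,9-dimethyldeca-1,3,8-trien-5-ol | CC(C)=CCC[C@@](C)(O)/C=C/C=C | intermediate
4 | tert-butyl{[(3E,5R)-5,9-dimethyldeca-1,3,8-trien-5-yl]oxy}dimethylsilane | CC(C)=CCC[C@@](C)(O[Si](C)(C)C(C)(C)C)/C=C/C=C | intermediate
5 | acrolein (prop-2-enal) | C=CC=O | starting material
6 | (1R,2S)-2-[(2R)-2-{[tert-butyl(dimethyl)silyl]oxy}-6-methylhept-5-en-2-yl]cyclohex-3-ene-1-carbaldehyde (formyl group cis to the side chain) | CC(C)=CCC[C@@](C)(O[Si](C)(C)C(C)(C)C)[C@@H]1[C@H](C=O)CCC=C1 | intermediate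
7 | tert-butyl{[(2R)-2-[(1R)-cyclohex-2-en-1-yl]-6-methylhept-5-en-2-yl]oxy}dimethylsilane | CC(C)=CCC[C@@](C)(O[Si](C)(C)C(C)(C)C)[C@@H]1CCCC=C1 | intermediate
8 | (2R)-2-[(1R)-cyclohex-2-en-1-yl]-6-methylhept-5-en-2-ol | CC(C)=CCC[C@@](C)(O)[C@@H]1CCCC=C1 | intermediate
9 | (2R,5S)-5-bromo-2-[(1R)-cyclohex-2-en-1-yl]-2,6,6-trimethyloxane | CC1(C)O[C@@](C)([C@@H]2CCCC=C2)CC[C@@H]1Br | intermediate
10 | (4R)-4-[(2R,5S)-5-bromo-2,6,6-trimethyloxan-2-yl]cyclohex-2-en-1-one | CC1(C)O[C@@](C)([C@@H]2CCC(=O)C=C2)CC[C@@H]1Br | intermediate
11 | triethyl{[(4R)-4-[(2R,5S)-5-bromo-2,6,6-trimethyloxan-2-yl]cyclohex-1-en-1-yl]oxy}silane (silyl enol ether, not isolated) | CC1(C)O[C@@](C)([C@@H]2CCC(O[Si](CC)(CC)CC)=CC2)CC[C@@H]1Br | intermediate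
12 | (2S,4R)-4-[(2R,5S)-5-bromo-2,6,6-trimethyloxan-2-yl]-2-chlorocyclohexan-1-one (chlorine trans to the oxanyl group) | CC1(C)O[C@@](C)([C@@H]2CCC(=O)[C@@H](Cl)C2)CC[C@@H]1Br | intermediate
13 | (2R,5S)-5-bromo-2-[(1R,3S)-3-chloro-4-methylidenecyclohexyl]-2,6,6-trimethyloxane | CC1(C)O[C@@](C)([C@@H]2CCC(=C)[C@@H](Cl)C2)CC[C@@H]1Br | intermediate
14 | deoxy isocaespitol, (2R,5S)-5-bromo-2-[(1R,3S,4S)-4-bromo-3-chloro-4-methylcyclohexyl]-2,6,6-trimethyloxane | CC1(C)O[C@@](C)([C@@H]2CC[C@](C)(Br)[C@@H](Cl)C2)CC[C@@H]1Br | target

**Step count and risks**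

Total step count: 10. Longest linear sequence: 10 steps (from 1 to 14).

Steps most likely to fail:

Step 3 (key step). The cycloaddition may be slow at the neopentyl-like diene terminus, the tertiary dienylic silyl ether may ionise in the acidic aqueous medium, and endo or facial selectivity may erode; an exo adduct would carry the wrong configuration at C1' through step 4. Fallback: setting out from 4, a Lewis-acid-catalysed Diels–Alder reaction with the chelating dienophile 3-acryloyl-1,3-oxazolidin-2-one is used. The catalyst is Cu(SbF6)2 with the enantiomer of 2,2'-(propane-2,2-diyl)bis(4-tert-butyl-4,5-dihydro-1,3-oxazole) that delivers the (1R,2S) adduct, in CH2Cl2. This should give the cis N-acyl oxazolidinone F1. LiOH/H2O2 would hydrolyse it to the carboxylic acid F2. Esterification with N-hydroxypyridine-2-thione (dicyclohexylcarbodiimide) would give the thiohydroxamate ester F3, and its photolysis with t-BuSH (Barton decarboxylation) comes back to the route at 7.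

Step 7. Hydrogen abstraction may also occur at the allylic methine C1', oxygen may be delivered to the other end of the allyl radical (C2'), and over-oxidation may follow, so that regioisomeric enones form. Fallback: setting out from 9, allylic hydroxylation with SeO2 (cat.) and t-BuOOH in CH2Cl2 is used; the ene reaction and [2,3]-sigmatropic shift return oxygen to the allylic CH2 and disfavour the hindered CH. This should give the allylic alcohol F4 as a mixture of carbinol epimers, and oxidation of F4 with MnO2 comes back to the route at 10.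

Step 9. The α-chloro ketone may epimerise at C3', lose HCl, or suffer attack at the C–Cl bond by the Lewis-acidic aluminium and titanium centres of the reagent. Fallback: setting out from 12, a Peterson olefination is used: addition of Me3SiCH2MgCl in the presence of CeCl3 (THF, −78 °C) to the ketone should give the β-hydroxysilane F5, and acid-promoted anti-elimination of F5 (aqueous HF, CH3CN) comes back to the route at 13.

Further compounds
F1 | step 3 | 3-{[(1R,2S)-2-[(2R)-2-{[tert-butyl(dimethyl)silyl]oxy}-6-methylhept-5-en-2-yl]cyclohex-3-en-1-yl]carbonyl}-1,3-oxazolidin-2-one | CC(C)=CCC[C@@](C)(O[Si](C)(C)C(C)(C)C)[C@@H]1[C@H](C(=O)N2CCOC2=O)CCC=C1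
F2 | step 3 | (1R,2S)-2-[(2R)-2-{[tert-butyl(dimethyl)silyl]oxy}-6-methylhept-5-en-2-yl]cyclohex-3-ene-1-carboxylic acid | CC(C)=CCC[C@@](C)(O[Si](C)(C)C(C)(C)C)[C@@H]1[C@H](C(O)=O)CCC=C1
F3 | step 3 | 2-sulfanylidenepyridin-1(2H)-yl (1R,2S)-2-[(2R)-2-{[tert-butyl(dimethyl)silyl]oxy}-6-methylhept-5-en-2-yl]cyclohex-3-ene-1-carboxylate | CC(C)=CCC[C@@](C)(O[Si](C)(C)C(C)(C)C)[C@@H]1[C@H](C(=O)ON2C=CC=CC2=S)CCC=C1
F4 | step 7 | (4R)-4-[(2R,5S)-5-bromo-2,6,6-trimethyloxan-2-yl]cyclohex-2-en-1-ol (both C1 epimers) | CC1(C)O[C@@](C)([C@@H]2CCC(O)C=C2)CC[C@@H]1Br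
F5 | step 9 | (2S,4R)-4-[(2R,5S)-5-bromo-2,6,6-trimethyloxan-2-yl]-2-chloro-1-[(trimethylsilyl)methyl]cyclohexan-1-ol (C1 configuration not defined) | CC1(C)O[C@@](C)([C@@H]2CCC(O)(C[Si](C)(C)C)[C@@H](Cl)C2)CC[C@@H]1Br
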